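**Retrosynthetic overview**
- The target comes from selective oxidation of the allylic C7-OH of a 6β,7β-diol lactone; the 6β-OH comes from α-face hydride reduction of a ring-B diosphenol (6-hydroxy-5,8-dien-7-one).
- Key step: the C6 oxygen is installed by [4+2] cycloaddition of singlet oxygen to the ring-B 2-silyloxy-1,3-diene of a 7-oxo-8-ene (endoperoxide → 6,7-dione); the enone comes from allylic oxidation of the 8(9)-alkene.
- The γ-lactone comes from reductive unmasking of a Seebach dioxolanone (C16 carbonyl → CH2OH) and lactonisation onto the C15 acid.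
- The C12–C13 bond comes from alkylation of the (S)-malic acid dioxolanone dianion (C13 bought, retention) with a C16 homoallylic iodide made from (+)-sclareolide (C5 and C10 bought).
- Ring order: rings A and B are bought in sclareolide; then the temporary dioxolanone; then the transient 2,3-dioxabicyclo[2.2.2]octene of the cycloaddition; the butyrolactone is closed last.

Assumption: the SMILES is read as the normal-series labdane (5S,6S,10S,13S)-6β,13-dihydroxy-7-oxolabd-8-en-15,16-olide; labdane numbering (C1–C20) is used in the explanations.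

**Step 1**
Reactants: 1 (S)-malic acid
Product: 2 2-[(2S,4S)-2-tert-butyl-5-oxo-1,3-dioxolan-4-yl]acetic acid
Conditions: pivalaldehyde, p-TsOH (cat.), H2SO4 (cat.), pentane, reflux (Dean–Stark); recrystallise
Reagents that add atoms: pivalaldehyde, CC(C)(C)C=O
Why: Acid-catalysed acetalisation (Seebach self-regeneration-of-stereocentre acetal) closes the five-membered dioxolanone on the α-hydroxy acid; the new acetal centre is set cis to the side chain under control of the bought C2 of malic acid, and the cis isomer is purified by crystallisation.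

**Step 2**
Reactants: 3 (+)-sclareolide
Product: 4 methyl 2-[(4aS,8aS)-2,5,5,8a-tetramethyl-3,4,4a,5,6,7,8,8a-octahydronaphthalen-1-yl]acetate
Conditions: H2SO4 (conc.), MeOH, 65 °C; AgNO3–silica chromatography
Reagents that add atoms: methanol, CO
Why: Acid-mediated alkyl–oxygen cleavage of the tertiary lactone (E1) with Zaitsev loss of H9 gives the tetrasubstituted 8(9)-alkene and Fischer esterification traps the acid; C5 and C10 are untouched and the minor Δ7 and exocyclic isomers are removed.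

**Step 3**
Reactants: 4 methyl 2-[(4aS,8aS)-2,5,5,8a-tetramethyl-3,4,4a,5,6,7,8,8a-octahydronaphthalen-1-yl]acetate
Product: 5 2-[(4aS,8aS)-2,5,5,8a-tetramethyl-3,4,4a,5,6,7,8,8a-octahydronaphthalen-1-yl]ethan-1-ol
Conditions: LiAlH4, THF, 0 °C
Reagents that add atoms: none
Why: Hydride reduction of the ester to the primary alcohol; the isolated tetrasubstituted alkene is inert.

**Step 4**
Reactants: 5 2-[(4aS,8aS)-2,5,5,8a-tetramethyl-3,4,4a,5,6,7,8,8a-octahydronaphthalen-1-yl]ethan-1-ol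
Product: 7 (4aS,8aS)-1-(2-iodoethyl)-2,5,5,8a-tetramethyl-3,4,4a,5,6,7,8,8a-octahydronaphthalene, via mesylate 6 (not isolated)
Conditions: MsCl, Et3N, CH2Cl2, 0 °C; then NaI, acetone, 50 °C
Reagents that add atoms: sodium iodide, [Na+].[I-]
Why: Mesylation followed by Finkelstein SN2 displacement at the primary carbon; no stereocentre is involved.

**Step 5**
Reactants: 2 2-[(2S,4S)-2-tert-butyl-5-oxo-1,3-dioxolan-4-yl]acetic acid + 7 (4aS,8aS)-1-(2-iodoethyl)-2,5,5,8a-tetramethyl-3,4,4a,5,6,7,8,8a-octahydronaphthalene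
Product: 9 2-[(2S,4S)-2-tert-butyl-5-oxo-4-{2-[(4aS,8aS)-2,5,5,8a-tetramethyl-3,4,4a,5,6,7,8,8a-octahydronaphthalen-1-yl]ethyl}-1,3-dioxolan-4-yl]acetic acid, via dilithium dianion 8 (not isolated)
Conditions: 2, LiN(SiMe3)2 (2.1 equiv), THF, −78 °C; then 7, DMPU, −78 → −30 °C; 1 M HCl
Reagents that add atoms: none
Why: Seebach alkylation with self-regeneration of the stereocentre: the dianion of 2 is alkylated (SN2) by the primary iodide on the face anti to the tert-butyl group, so C13 forms with overall retention, controlled by the acetal centre that (S)-malic acid had set.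

**Step 6**
Reactants: 9 2-[(2S,4S)-2-tert-butyl-5-oxo-4-{2-[(4aS,8aS)-2,5,5,8a-tetramethyl-3,4,4a,5,6,7,8,8a-octahydronaphthalen-1-yl]ethyl}-1,3-dioxolan-4-yl]acetic acid
Product: 10 2-[(2S,4S)-2-tert-butyl-5-oxo-4-{2-[(4aS,8aS)-2,5,5,8a-tetramethyl-3-oxo-3,4,4a,5,6,7,8,8a-octahydronaphthalen-1-yl]ethyl}-1,3-dioxolan-4-yl]acetic acid
Conditions: CrO3, 3,5-dimethylpyrazole, CH2Cl2, −20 °C
Reagents that add atoms: chromium trioxide, O=[Cr](=O)=O
Why: Allylic oxidation (CrO3–3,5-dimethylpyrazole) takes the ring methylene C7 of the tetrasubstituted alkene to the conjugated enone, the hindered chain methylene C11 and the C8 methyl reacting much more slowly; the acid, the acetal and all stereocentres are unaffected.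

**Step 7**
Reactants: 10 2-[(2S,4S)-2-tert-butyl-5-oxo-4-{2-[(4aS,8aS)-2,5,5,8a-tetramethyl-3-oxo-3,4,4a,5,6,7,8,8a-octahydronaphthalen-1-yl]ethyl}-1,3-dioxolan-4-yl]acetic acid
Product: 14 2-[(2S,4S)-2-tert-butyl-4-{2-[(8aR)-4-hydroxy-2,5,5,8a-tetramethyl-3-oxo-3,5,6,7,8,8a-hexahydronaphthalen-1-yl]ethyl}-5-oxo-1,3-dioxolan-4-yl]acetic acid, via silyloxydiene 11 (not isolated), via endoperoxide 12 (not isolated), via silylperoxy enone 13 (not isolated)
Conditions: LiN(SiMe3)2 (2.2 equiv), Me3SiCl, THF, −78 °C; then O2, 5,10,15,20-tetraphenylporphyrin (cat.), hν, CH2Cl2, −78 → −20 °C; then Ar purge, 1,8-diazabicyclo[5.4.0]undec-7-ene (DBU), 0 °C → rt; aq. NaH2PO4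
Reagents that add atoms: oxygen, O=O
Why: Kinetic α′-enolisation and O-silylation give the s-cis ring-B 2-silyloxy-1,3-diene, which takes up singlet oxygen in a hetero-Diels–Alder [4+2] cycloaddition across C6/C9 from the α-face; silyl-assisted retro-oxa-Michael opening of the endoperoxide and Kornblum–DeLaMare elimination give the 6,7-dione, which enolises to the diosphenol, so the C6 (and C5) configuration is deliberately erased here.

**Step 8**
Reactants: 14 2-[(2S,4S)-2-tert-butyl-4-{2-[(8aR)-4-hydroxy-2,5,5,8a-tetramethyl-3-oxo-3,5,6,7,8,8a-hexahydronaphthalen-1-yl]ethyl}-5-oxo-1,3-dioxolan-4-yl]acetic acid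
Product: 16 (4S)-4-{2-[(3R,4S,4aS,8aS)-3,4-dihydroxy-2,5,5,8a-tetramethyl-3,4,4a,5,6,7,8,8a-octahydronaphthalen-1-yl]ethyl}-4-hydroxyoxolan-2-one, via seco acid 15 (not isolated)
Conditions: LiBH4, THF–MeOH (10:1), 0 °C → rt; then 1 M HCl to pH 3, 0 °C → rt
Reagents that add atoms: none
Why: Borohydride reduces C7=O, the freed enol ketonises by α-face protonation at C5 (trans-decalin) and the resulting C6 ketone takes hydride from the α-face, anti to the axial C4β and C10β methyls, giving 6β-OH; the dioxolanone carbonyl is reduced with loss of the pivalaldehyde acetal while the carboxylate survives, and acidification closes the γ-lactone with C13 retained (the 7-epimer, if formed, converges in the next step).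

**Step 9**
Reactants: 16 (4S)-4-{2-[(3R,4S,4aS,8aS)-3,4-dihydroxy-2,5,5,8a-tetramethyl-3,4,4a,5,6,7,8,8a-octahydronaphthalen-1-yl]ethyl}-4-hydroxyoxolan-2-one
Product: 17 (4S)-4-hydroxy-4-{2-[(4S,4aS,8aS)-4-hydroxy-2,5,5,8a-tetramethyl-3-oxo-3,4,4a,5,6,7,8,8a-octahydronaphthalen-1-yl]ethyl}oxolan-2-one
Conditions: MnO2, CH2Cl2, rt
Reagents that add atoms: none
Why: Chemoselective MnO2 oxidation of the allylic C7 alcohol restores the 7-oxo-8-ene; the hindered non-allylic 6β-OH and the tertiary 13-OH are inert and the neutral conditions do not epimerise C6.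

**Compound list**
1 | (S)-malic acid, (2S)-2-hydroxybutanedioic acid | OC(=O)C[C@H](O)C(=O)O | starting material
2 | 2-[(2S,4S)-2-tert-butyl-5-oxo-1,3-dioxolan-4-yl]acetic acid (cis) | CC(C)(C)[C@H]1O[C@@H](CC(=O)O)C(=O)O1 | intermediate
3 | (+)-sclareolide, (3aR,5aS,9aS,9bR)-3a,6,6,9a-tetramethyldecahydronaphtho[2,1-b]furan-2(1H)-one | C[C@]12CCCC(C)(C)[C@@H]1CC[C@@]3(C)OC(=O)C[C@H]23 | starting material
4 | methyl 2-[(4aS,8aS)-2,5,5,8a-tetramethyl-3,4,4a,5,6,7,8,8a-octahydronaphthalen-1-yl]acetate | CC1=C(CC(=O)OC)[C@@]2(C)CCCC(C)(C)[C@@H]2CC1 | intermediate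
5 | 2-[(4aS,8aS)-2,5,5,8a-tetramethyl-3,4,4a,5,6,7,8,8a-octahydronaphthalen-1-yl]ethan-1-ol | CC1=C(CCO)[C@@]2(C)CCCC(C)(C)[C@@H]2CC1 | intermediate
6 | 2-[(4aS,8aS)-2,5,5,8a-tetramethyl-3,4,4a,5,6,7,8,8a-octahydronaphthalen-1-yl]ethyl methanesulfonate | CC1=C(CCOS(C)(=O)=O)[C@@]2(C)CCCC(C)(C)[C@@H]2CC1 | intermediate
7 | (4aS,8aS)-1-(2-iodoethyl)-2,5,5,8a-tetramethyl-3,4,4a,5,6,7,8,8a-octahydronaphthalene | CC1=C(CCI)[C@@]2(C)CCCC(C)(C)[C@@H]2CC1 | intermediate
8 | dilithium dianion of 2 (lithium dioxolanone enolate and lithium carboxylate) | [Li+].[Li+].CC(C)(C)[C@H]1OC(CC(=O)[O-])=C([O-])O1 | intermediate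
9 | 2-[(2S,4S)-2-tert-butyl-5-oxo-4-{2-[(4aS,8aS)-2,5,5,8a-tetramethyl-3,4,4a,5,6,7,8,8a-octahydronaphthalen-1-yl]ethyl}-1,3-dioxolan-4-yl]acetic acid | CC(C)(C)[C@H]1O[C@@](CCC2=C(C)CC[C@H]3C(C)(C)CCC[C@]23C)(CC(=O)O)C(=O)O1 | intermediate
10 | 2-[(2S,4S)-2-tert-butyl-5-oxo-4-{2-[(4aS,8aS)-2,5,5,8a-tetramethyl-3-oxo-3,4,4a,5,6,7,8,8a-octahydronaphthalen-1-yl]ethyl}-1,3-dioxolan-4-yl]acetic acid | CC(C)(C)[C@H]1O[C@@](CCC2=C(C)C(=O)C[C@H]3C(C)(C)CCC[C@]23C)(CC(=O)O)C(=O)O1 | intermediate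
11 | trimethylsilyl ester of 10 as its ring-B 2-(trimethylsilyloxy)-1,3-diene, C6=C7(OSiMe3)–C8=C9, (4aS,8aS) | CC(C)(C)[C@H]1O[C@@](CCC2=C(C)C(O[Si](C)(C)C)=C[C@H]3C(C)(C)CCC[C@]23C)(CC(=O)O[Si](C)(C)C)C(=O)O1 | intermediate
12 | 6α,9α-epidioxide of 11 (2,3-dioxabicyclo[2.2.2]oct-5-ene across C6/C9, peroxide bridge on the α-face) | CC(C)(C)[C@H]1O[C@@](CC[C@@]25OO[C@@H](C(O[Si](C)(C)C)=C2C)[C@H]3C(C)(C)CCC[C@@]35C)(CC(=O)O[Si](C)(C)C)C(=O)O1 | intermediate
13 | trimethylsilyl 2-[(2S,4S)-2-tert-butyl-5-oxo-4-{2-[(4R,4aS,8aS)-2,5,5,8a-tetramethyl-3-oxo-4-(trimethylsilylperoxy)-3,4,4a,5,6,7,8,8a-octahydronaphthalen-1-yl]ethyl}-1,3-dioxolan-4-yl]acetate (6α-silylperoxy enone) | CC(C)(C)[C@H]1O[C@@](CCC2=C(C)C(=O)[C@H](OO[Si](C)(C)C)[C@H]3C(C)(C)CCC[C@]23C)(CC(=O)O[Si](C)(C)C)C(=O)O1 | intermediate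
14 | 2-[(2S,4S)-2-tert-butyl-4-{2-[(8aR)-4-hydroxy-2,5,5,8a-tetramethyl-3-oxo-3,5,6,7,8,8a-hexahydronaphthalen-1-yl]ethyl}-5-oxo-1,3-dioxolan-4-yl]acetic acid (diosphenol, 10β-methyl) | CC(C)(C)[C@H]1O[C@@](CCC2=C(C)C(=O)C(O)=C3C(C)(C)CCC[C@]23C)(CC(=O)O)C(=O)O1 | intermediate
15 | (3S)-5-[(3R,4S,4aS,8aS)-3,4-dihydroxy-2,5,5,8a-tetramethyl-3,4,4a,5,6,7,8,8a-octahydronaphthalen-1-yl]-3-hydroxy-3-(hydroxymethyl)pentanoic acid | CC1=C(CC[C@@](O)(CO)CC(=O)O)[C@@]2(C)CCCC(C)(C)[C@@H]2[C@H](O)[C@@H]1O | intermediate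
16 | (4S)-4-{2-[(3R,4S,4aS,8aS)-3,4-dihydroxy-2,5,5,8a-tetramethyl-3,4,4a,5,6,7,8,8a-octahydronaphthalen-1-yl]ethyl}-4-hydroxyoxolan-2-one (6β,7β-diol) | CC1=C(CC[C@@]2(O)COC(=O)C2)[C@@]2(C)CCCC(C)(C)[C@@H]2[C@H](O)[C@@H]1O | intermediate
17 | (4S)-4-hydroxy-4-{2-[(4S,4aS,8aS)-4-hydroxy-2,5,5,8a-tetramethyl-3-oxo-3,4,4a,5,6,7,8,8a-octahydronaphthalen-1-yl]ethyl}oxolan-2-one | CC1=C(CC[C@@]2(O)COC(=O)C2)[C@@]2(C)CCCC(C)(C)[C@@H]2[C@H](O)C1=O | target

**Step count and risks**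
Total step count: 9. Longest linear sequence: 8 steps (3 → 4 → 5 → 7 → 9 → 10 → 14 → 16 → 17).

The three steps most likely to fail:

- **Step 5 (alkylation).** The unactivated homoallylic iodide may react too slowly or undergo E2 with the basic dianion. The fallback sets out from 5 (coupled again with 2 through 8) and comes back at 9. Dess–Martin periodinane oxidises 5 to the aldehyde F5. Dianion 8 adds to it at −78 °C (aldol, same face anti to tert-butyl) to give the C12-hydroxy adduct F6 as a mixture of C12 epimers. PhOC(S)Cl/pyridine/4-dimethylaminopyridine converts it into the O-phenyl thionocarbonate F7, and Bu3SnH/azobisisobutyronitrile in toluene at 80 °C (Barton–McCombie deoxygenation) removes the C12 oxygen to give 9.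

- **Step 7 (photooxygenation).** Enolisation could go to the γ-position (C11), or the endoperoxide could collapse to a 9-hydroxy product. The fallback sets out from 10 and comes back at 14. The silyloxydiene 11 is made as before but oxidised with dimethyldioxirane in acetone at −40 °C (Rubottom oxidation) instead of singlet oxygen, which after mild acidic desilylation gives the 6α-hydroxy enone F8. Dess–Martin periodinane then oxidises this alcohol to the 6,7-dione, which enolises to 14.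

- **Step 2 (alkene regiochemistry).** Acid treatment may give too much of the Δ7 and exocyclic isomers. The fallback sets out from 3 and comes back at 5. LiAlH4 reduces 3 to the 8α,12-diol F1. Ac2O/pyridine acetylates only the primary hydroxyl to give the 12-monoacetate F2. SOCl2/pyridine at −78 °C dehydrates the tertiary alcohol to the exocyclic 8(17)-alkene acetate F3. p-TsOH (cat.) in toluene at 80 °C isomerises it to the tetrasubstituted 8(9)-alkene acetate F4, and K2CO3/MeOH gives 5.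

**Further compounds**
F1 | step 2 | (1R,2R,4aS,8aS)-1-(2-hydroxyethyl)-2,5,5,8a-tetramethyldecahydronaphthalen-2-ol (8α,12-diol) | C[C@]12CCCC(C)(C)[C@@H]1CC[C@@](C)(O)[C@@H]2CCO
F2 | step 2 | 2-[(1R,2R,4aS,8aS)-2-hydroxy-2,5,5,8a-tetramethyldecahydronaphthalen-1-yl]ethyl acetate | C[C@]12CCCC(C)(C)[C@@H]1CC[C@@](C)(O)[C@@H]2CCOC(C)=O
F3 | step 2 | 2-[(1S,4aS,8aS)-5,5,8a-trimethyl-2-methylidenedecahydronaphthalen-1-yl]ethyl acetate | C[C@]12CCCC(C)(C)[C@@H]1CCC(=C)[C@@H]2CCOC(C)=O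
F4 | step 2 | 2-[(4aS,8aS)-2,5,5,8a-tetramethyl-3,4,4a,5,6,7,8,8a-octahydronaphthalen-1-yl]ethyl acetate | CC1=C(CCOC(C)=O)[C@@]2(C)CCCC(C)(C)[C@@H]2CC1
F5 | step 5 | 2-[(4aS,8aS)-2,5,5,8a-tetramethyl-3,4,4a,5,6,7,8,8a-octahydronaphthalen-1-yl]acetaldehyde | CC1=C(CC=O)[C@@]2(C)CCCC(C)(C)[C@@H]2CC1
F6 | step 5 | 2-[(2S,4R)-2-tert-butyl-4-{1-hydroxy-2-[(4aS,8aS)-2,5,5,8a-tetramethyl-3,4,4a,5,6,7,8,8a-octahydronaphthalen-1-yl]ethyl}-5-oxo-1,3-dioxolan-4-yl]acetic acid (C12 epimers) | CC(C)(C)[C@H]1O[C@@](C(O)CC2=C(C)CC[C@H]3C(C)(C)CCC[C@]23C)(CC(=O)O)C(=O)O1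
F7 | step 5 | O-phenyl thionocarbonate of F6 at the C12 hydroxyl | CC(C)(C)[C@H]1O[C@@](C(OC(=S)Oc2ccccc2)CC2=C(C)CC[C@H]3C(C)(C)CCC[C@]23C)(CC(=O)O)C(=O)O1
F8 | step 7 | 2-[(2S,4S)-2-tert-butyl-4-{2-[(4R,4aS,8aS)-4-hydroxy-2,5,5,8a-tetramethyl-3-oxo-3,4,4a,5,6,7,8,8a-octahydronaphthalen-1-yl]ethyl}-5-oxo-1,3-dioxolan-4-yl]acetic acid (6α-hydroxy enone) | CC(C)(C)[C@H]1O[C@@](CCC2=C(C)C(=O)[C@H](O)[C@H]3C(C)(C)CCC[C@]23C)(CC(=O)O)C(=O)O1
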